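**Retrosynthetic overview**
- The target is reached by syn-hydration (hydroboration–oxidation, with loss of the phenol acetates) of a C2-symmetric trans-2,5-diaryl-3,4-dimethyl-2,5-dihydrofuran. Its two alkene faces are equivalent, so only the position of boron (away from the neighbouring aryl) has to be controlled.
- The dihydrofuran comes from an enantioselective, oxygen-extruding ring contraction of a meso cis-3,6-diaryl-1,2-dioxine with a chiral phosphine (six-membered to five-membered ring, inversion at one benzylic carbon).
- The meso-dioxine comes from singlet-oxygen addition to an (E,E)-1,4-diaryl-2,3-dimethylbuta-1,3-diene.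
- The diene comes from a twofold Heck arylation of 2,3-dimethylbuta-1,3-diene with 4-bromo-2-methoxyphenyl acetate, itself made from catechol (O-methylation, para-bromination, acetylation).
- Ring order: the 1,2-dioxine is formed first and is then contracted to the oxolane, the only ring of the target.

Assumption: the sense of induction of the chiral phospholane in step 5 cannot be predicted; both enantiomers are commercially available, and the first run settles which of them gives 10.

**Step 1**
Reactants: 1 catechol (benzene-1,2-diol)
Product: 2 2-methoxyphenol (guaiacol)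
Conditions: MeI (1.05 equiv), Li2CO3 (1.1 equiv), DMF, 55 °C
Reagents that add atoms: iodomethane, CI
Why: Williamson O-methylation; the lithium counter-ion chelates the catechol monoanion and the first ether lowers the acidity of the remaining hydroxyl, so alkylation stops largely at the mono-ether (traces of veratrole and catechol are removed by base extraction and distillation).

**Step 2**
Reactants: 2 2-methoxyphenol
Product: 4 4-bromo-2-methoxyphenyl acetate, via 4-bromo-2-methoxyphenol 3 (not isolated)
Conditions: NBS (1.0 equiv), MeCN, −10 to 0 °C; then Et3N, Ac2O, DMAP (cat.), 0 °C to rt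
Reagents that add atoms: N-bromosuccinimide, O=C1CCC(=O)N1Br; acetic anhydride, CC(=O)OC(C)=O
Why: Electrophilic aromatic bromination goes para to the free hydroxyl (the stronger donor), and DMAP-catalysed acetylation in the same flask makes the ring too electron-poor to ionise the benzylic C–O bonds formed later.

**Step 3**
Reactants: 4 4-bromo-2-methoxyphenyl acetate (2.2 equiv); 5 2,3-dimethylbuta-1,3-diene
Product: 7 (1E,3E)-1,4-bis(4-acetoxy-3-methoxyphenyl)-2,3-dimethylbuta-1,3-diene, via mono-arylated diene 6 (not isolated)
Conditions: Pd(OAc)2 (5 mol %), P(o-tol)3 (12 mol %), NaOAc (2.5 equiv), DMAc, 110 °C, sealed tube; crystallisation of the E,E isomer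
Reagents that add atoms: none
Why: Twofold Mizoroki–Heck arylation; each ArPdBr adds to a terminal CH2 of the diene and the allylpalladium formed loses a benzylic β-hydrogen to restore a conjugated diene, giving the thermodynamically preferred E geometry at both new trisubstituted double bonds.

**Step 4**
Reactants: 7 (1E,3E)-1,4-bis(4-acetoxy-3-methoxyphenyl)-2,3-dimethylbuta-1,3-diene
Product: 8 (3R,6S)-3,6-bis(4-acetoxy-3-methoxyphenyl)-4,5-dimethyl-3,6-dihydro-1,2-dioxine (cis, meso)
Conditions: O2, tetraphenylporphyrin (1 mol %), CH2Cl2, white LED, −20 to 0 °C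
Reagents that add atoms: dioxygen, O=O
Why: Sensitised singlet-oxygen [4+2] cycloaddition to the s-cis diene is suprafacial, so the E,E geometry becomes the cis (meso) arrangement of the two benzylic stereocentres.

**Step 5**
Reactants: 8 (3R,6S)-3,6-bis(4-acetoxy-3-methoxyphenyl)-4,5-dimethyl-3,6-dihydro-1,2-dioxine
Product: 10 (2R,5R)-2,5-bis(4-acetoxy-3-methoxyphenyl)-3,4-dimethyl-2,5-dihydrofuran, via dioxaphosphorane 9 (not isolated)
Conditions: trans-2,5-dimethyl-1-phenylphospholane (1.1 equiv, the enantiomer that gives 10), toluene, 4 Å MS, −78 to −20 °C; one recrystallisation to raise ee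
Reagents that add atoms: none
Why: Proposed new method: enantiotopos-selective deoxygenative ring contraction of a meso-1,2-dioxine by a C2-symmetric chiral phosphine; the phosphine inserts into the O–O bond to give pentacoordinate dioxaphosphorane 9, whose two P–O bonds are diastereotopic in the chiral phospholane environment, so one ionises preferentially and the freed alkoxide (on the R carbon) displaces the phosphine oxide from the other (S) benzylic carbon by intramolecular SN2 with inversion, converting the cis dioxine into the trans (2R,5R) dihydrofuran, and any SN1 leakage gives only the separable cis (meso) isomer; the closest known reactions are the racemic triphenylphosphine deoxygenation of monocyclic 3,6-dihydro-1,2-dioxines to 2,5-dihydrofurans with inversion at one carbon and the chiral-amine Kornblum–DeLaMare desymmetrisation of meso endoperoxides.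

**Step 6**
Reactants: 10 (2R,5R)-2,5-bis(4-acetoxy-3-methoxyphenyl)-3,4-dimethyl-2,5-dihydrofuran
Product: 12 (2R,3S,4R,5S)-2,5-bis(4-hydroxy-3-methoxyphenyl)-3,4-dimethyloxolan-3-ol, via tertiary alkylborane 11 (not isolated)
Conditions: BH3·THF (3 equiv), THF, 0 °C to rt; then 3 M NaOH, 30% H2O2, 0 °C to rt; NH4Cl work-up
Reagents that add atoms: hydrogen peroxide, OO
Why: Hydroboration–oxidation; syn addition of H–B to the tetrasubstituted alkene (faces equivalent by the C2 axis) places boron on the alkene carbon at the face anti to its neighbouring aryl and hydrogen on the other carbon of the same face, and oxidation with retention gives the C3 hydroxyl trans to the C2 aryl and cis to the C4 hydrogen with both methyls cis, while hydroxide/hydroperoxide cleaves the two aryl acetates in the same pot.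

**Compound list**
1 | catechol (benzene-1,2-diol) | Oc1ccccc1O | starting material
2 | 2-methoxyphenol (guaiacol) | COc1ccccc1O | intermediate
3 | 4-bromo-2-methoxyphenol | COc1cc(Br)ccc1O | intermediate
4 | 4-bromo-2-methoxyphenyl acetate | COc1cc(Br)ccc1OC(C)=O | intermediate
5 | 2,3-dimethylbuta-1,3-diene | C=C(C)C(C)=C | starting material
6 | 4-[(1E)-2,3-dimethylbuta-1,3-dien-1-yl]-2-methoxyphenyl acetate (mono-arylated diene) | COc1cc(/C=C(C)/C(C)=C)ccc1OC(C)=O | intermediate
7 | (1E,3E)-1,4-bis(4-acetoxy-3-methoxyphenyl)-2,3-dimethylbuta-1,3-diene | COc1cc(/C=C(C)/C(C)=C/c2ccc(OC(C)=O)c(OC)c2)ccc1OC(C)=O | intermediate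
8 | (3R,6S)-3,6-bis(4-acetoxy-3-methoxyphenyl)-4,5-dimethyl-3,6-dihydro-1,2-dioxine (cis, meso) | COc1cc([C@@H]2OO[C@H](c3ccc(OC(C)=O)c(OC)c3)C(C)=C2C)ccc1OC(C)=O | intermediate
9 | spiro dioxaphosphorane: phosphorus of trans-2,5-dimethyl-1-phenylphospholane inserted into the O–O bond of 8 (4,7-dihydro-1,3,2-dioxaphosphepine ring, aryl groups still cis; phospholane drawn without its configuration) | COc1cc([C@@H]2OP3(c4ccccc4)(C(C)CCC3C)O[C@H](c3ccc(OC(C)=O)c(OC)c3)C(C)=C2C)ccc1OC(C)=O | intermediate
10 | (2R,5R)-2,5-bis(4-acetoxy-3-methoxyphenyl)-3,4-dimethyl-2,5-dihydrofuran (trans, C2-symmetric) | COc1cc([C@H]2O[C@H](c3ccc(OC(C)=O)c(OC)c3)C(C)=C2C)ccc1OC(C)=O | intermediate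
11 | tertiary alkylborane: 10 with H at C4 and BH2 at C3 added to the same face, BH2 trans to the C2 aryl, both methyls cis, acetates intact | COc1cc([C@H]2O[C@H](c3ccc(OC(C)=O)c(OC)c3)[C@@](C)(B)[C@@H]2C)ccc1OC(C)=O | intermediate
12 | (2R,3S,4R,5S)-2,5-bis(4-hydroxy-3-methoxyphenyl)-3,4-dimethyloxolan-3-ol | COc1cc([C@H]2O[C@H](c3ccc(O)c(OC)c3)[C@@](C)(O)[C@@H]2C)ccc1O | target

**Total step count:** 6. **Longest linear sequence:** 6 steps (1 to 12).

**Steps most likely to fail**

Step 3 (twofold Heck). The risk is β-hydride elimination towards a methyl group, giving exo-methylene regioisomers and E/Z mixtures. The fallback sets out from 4 and comes back at 7. Sonogashira coupling of 4 with propyne (Pd(PPh3)2Cl2, CuI, Et3N, THF, 50 °C) gives 2-methoxy-4-(prop-1-yn-1-yl)phenyl acetate F1. Head-to-head reductive coupling of two molecules on zirconocene (Cp2ZrCl2 with 2 n-BuLi, THF, −78 °C to rt; aryl groups prefer the carbons next to zirconium) gives the 2,5-diaryl-3,4-dimethylzirconacyclopentadiene F2. Protonolysis (3 M HCl, 0 °C) releases 7 with both double bonds E by construction.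

Step 5 (proposed desymmetrising ring contraction). The risks are low enantioselectivity, SN1 leakage to the cis isomer and SN2′ closure to a vinyl oxirane.

Step 6 (hydroboration of a hindered tetrasubstituted alkene). The risks are sluggish addition and imperfect placement of boron. The fallback sets out from 10 and comes back at 12. Epoxidation of 10 (mCPBA, NaHCO3, CH2Cl2, 0 °C; only one epoxide is possible because the faces are equivalent) gives the 3,4-epoxide F3. Excess LiNEt2 (Et2O/THF, 0 °C to rt) removes a proton from the less hindered methyl group, the one on the carbon whose neighbouring aryl lies on the opposite face. This opens the epoxide and cleaves both acetates, giving (2R,3S,5R)-2,5-bis(4-hydroxy-3-methoxyphenyl)-3-methyl-4-methylideneoxolan-3-ol F4. Hydroxyl-directed hydrogenation ([Ir(cod)(PCy3)(py)]PF6, H2 1 atm, CH2Cl2) delivers hydrogen to the face of the tertiary hydroxyl and gives 12.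

**Further compounds**
F1 | step 3 | 2-methoxy-4-(prop-1-yn-1-yl)phenyl acetate | CC#Cc1ccc(OC(C)=O)c(OC)c1
F2 | step 3 | 1,1-bis(cyclopentadienyl)-2,5-bis(4-acetoxy-3-methoxyphenyl)-3,4-dimethylzirconacyclopenta-2,4-diene | CC1=C(c2ccc(OC(C)=O)c(OC)c2)[Zr](C2C=CC=C2)(C2C=CC=C2)C(c2ccc(OC(C)=O)c(OC)c2)=C1C
F3 | step 6 | 3,4-epoxide of 10: 2,4-bis(4-acetoxy-3-methoxyphenyl)-1,5-dimethyl-3,6-dioxabicyclo[3.1.0]hexane, aryl groups trans | COc1cc([C@H]2O[C@H](c3ccc(OC(C)=O)c(OC)c3)[C@@]3(C)O[C@]32C)ccc1OC(C)=O
F4 | step 6 | (2R,3S,5R)-2,5-bis(4-hydroxy-3-methoxyphenyl)-3-methyl-4-methylideneoxolan-3-ol | COc1cc([C@H]2O[C@H](c3ccc(O)c(OC)c3)[C@@](C)(O)C2=C)ccc1O
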